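The numbers in the tables are calculated for substances that don't exist; scatter was added.

Decide first to follow the second end groups: each link uses one, and you may suspect the protic impurity of taking them too.

| flask | first end groups | second end groups | one-sided end groups | protic impurity | remark | time |
|---|---|---|---|---|---|---|
| gamma | 33 mM | 29.7 mM | 0.33 mM | 16.5 mM | run made earlier |  |
| zeta | 33 mM | 29.7 mM | 0.46 mM | 16.5 mM | run made earlier |  |
| delta | 33 mM | 29.7 mM | 0.73 mM | 16.5 mM | run made earlier |  |
| alder | 33 mM | 29.7 mM | 0.330 mM | 16.5 mM | everything together at the start | 4.0 min |
| elm | 33 mM | 29.7 mM (fed, over 3.0 min) | 0.330 mM | 16.5 mM | all else is in the flask from the start; the feed brings no volume worth counting | 4.0 min |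
| ash | 33 mM (in portions, 4, over 3.0 min) | 29.7 mM | 0.330 mM | 16.5 mM | first portion at the start, last at 3.0 min | 4.0 min |
| birch | 33 mM (fed, over 3.0 min) | 29.7 mM | 0.330 mM | 16.5 mM | all else is in the flask from the start; the feed brings no volume worth counting | 4.0 min |

- gamma (time / min: links / %, first end groups / %): 0.200: 44, 56; 0.667: 65, 30; 1.00: 71, 26; 1.50: 76, 21; 2.50: 77, 17
- zeta (time / min: links / %, first end groups / %): 0.500: 61, 35; 1.00: 72, 25; 1.33: 73, 22; 2.00: 76, 15; 2.50: 78, 17
- delta (time / min: links / %, first end groups / %): 0.500: 64, 35; 1.00: 70, 24; 1.33: 74, 21; 2.00: 77, 18; 2.50: 75, 18

(readings scatter by 1.5 percentage points)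



- the best flask by amount of links, in percent of the first end groups charged; "all alike" if 1.5 percentage points covers them all (alder / elm / ash / birch / all alike)
- amount of links at the end, in percent of the first end groups charged, alder
- amount of links at the end, in percent of the first end groups charged, elm
- amount of links at the end, in percent of the first end groups charged, ash
- amount of links at the end, in percent of the first end groups charged, birch

Work in fractions of the first end groups charged, and call the fraction still standing a. In the gamma run a falls to 56% by 0.200 min. Taking the mean second end groups over that stretch, you get a link pace of 4.26 min⁻¹ at full charge, scaling with a. Now suppose a second end group has a rival fate at a steady quench pace, pseudo-first-order in the second end groups, a supposition that treats the protic impurity as if it stayed at its charge. Both rates scale with the second end groups standing, so these cancel: quench over link is quench pace divided by the product of link pace and a. Summed over a batch, the fraction lost is quench pace over link pace, times the logarithm of charge over what stands.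

The gamma run charged 90.0%, and 83.0% of the first end groups had gone by 2.50 min. That loses 7.00% and gives 0.168 min⁻¹. The weak link is the shortfall of 6.00% in links plus first end groups. If each side loss consumes a link and a first end group, links ever made are 80.0%, the loss is 10.0%, and the quench pace, the fraction of second end groups quenched per minute, is 0.241 min⁻¹.

Alder starts at a ratio of 0.0564. In birch I take the link rate as held to the feed, so the ratio starts at 0.650, far higher than in alder. On this reckoning birch's second end groups reach zero at 2.08 min, giving 69.3% links made and 66.3% after the side loss. I put ash beside birch, and elm, where first end groups stand from the start, near alder.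

The forecast calls the levelling “an equilibrium-like stall” and gives 77%, 73%, 74% and 75%, with alder best; for birch it stands above my reckoning.

    first end groups + second end groups → links (k = 2.30 L mol⁻¹ s⁻¹)
    first end groups + one-sided end groups → capped ends (k = 35.5 L mol⁻¹ s⁻¹)
    first end groups + links → side product (k = 0.0272 L mol⁻¹ s⁻¹)
    second end groups + protic impurity → quenched reagent (k = 0.251 L mol⁻¹ s⁻¹)

Alder gives 77.5%, elm 73.8%, ash 63.8% and birch 63.4%, so alder leads. Birch holds 7.68 mM of quenched reagent, more than the 2.86 mM in alder, against 6.82 mM reckoned. Take the neighbour of birch charged with 56 mM of first end groups. The same 0.241 min⁻¹ starts its ratio at 0.383, and the reckoning reaches zero second end groups at 1.35 min with 4.55 mM counted as quenched. That neighbour holds 6.05 mM of quenched reagent, with links at 38.2% of its own charge.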